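J 1.0 mM; X 1.05 mM; time 30 s; volume of the second phase over the first 0.50

    J.Z ⇌ L (K1 = 0.56, k1 = 0.0240 /s)
    Z + J.Z → Z.J.Z (k2 = 47.5 /M/s)
    J + Z → J.Z (k3 = 34.1 /M/s)
    Z ⇌ X, rate k4*([Z] - [X]/K4) per volume of the first phase (K4 = 0.53, k4 = 0.0110 /s)

* how much J.Z there is at 30 s, in percent of the J charged
* the change that raises the amount of J.Z at 30 s, in percent of the J charged most ("none" if none brings more than 2 percentage points) (teal / ochre / none)
* amount of J.Z at 30 s, in percent of the J charged, after teal

- teal: doubling the amount of X, all else as stated
- ochre: doubling the transfer coefficient of step 4, all else as stated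

- in the second phase: X; everything else is in the first
- charges count per volume of the first phase; a concentration in a rate is the amount of a species over the volume of its own phase; every rate counts per litre of the first phase
- run time (flask): 30 s

Start from the balance of J: cJ, cJ.Z, cZ.J.Z and cL sum to 1.0 mM at every moment, so J.Z is what J has lost, minus what went on to Z.J.Z and L. Now draw cZ. It starts at nothing and climbs with slope 0.0436 mM/s, since X stands in its own phase at its charge over the volume ratio. X drains with rate constant 0.0415 /s. Z leaves, pseudo-first-order, with 0.0451 /s; hold J at its charge here and set aside the attack of Z on J.Z. Feed and loss cross at 23.1 s, where cZ tops out near 0.370 mM and bends over.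

Divide the rate of J's loss by cJ, and the time integral of 34.1 /M/s times cZ, the exposure E, replaces the clock: cJ is its charge times exp(-E). Under this hump E reaches 0.296 at 30 s, which leaves 74.4 % of J. Divide the second addition's rate by the first's, and time drops out again, with the selectivity factor 1.39. Step 1 runs both ways and relaxes with 0.0669 /s; assume that J.Z and L together rise in a straight line over the run, and then L holds a share 0.204 of the two at 30 s, which divides J.Z by 1.26. That gives y = 16.5 %.

Teal makes E 0.592, so yb = 23.2 %. Ochre doubles k4, which doubles the feed slope and the drain of X and raises the loss of Z, and it makes E 0.383, so J.Z reaches 19.3 %. My choice is teal.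

The forecast says 17 %, teal and 24 %: “Doubling X about doubles Z throughout”.

The flask gives 17.5 % with 74 % of J left; teal wins, gaining 7.2 percentage points against 3.5 points for ochre, and reaches 24.7 %. J.Z has moved by 5 points with X charged at 0.658 mM or 1.64 mM. Now take the neighbour flask charged with 4.0 mM of J. There Z leaves with 0.147 /s, faster than in the first flask, so E drops to 0.147. That reckons 86.3 % of its J left and J.Z at 9.79 %. Its run reads 86 % of J left and J.Z at 10.0 %.

All constants are those of an exercise; the result is computed.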